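**Plan**

1. Labdane numbering is used: ring B = C5–C10, cyclobutane = C8/C9/C14/C15, cyclopentane = C9/C11/C12/C13/C14. Retrosynthetic cuts, in order: the C6–OAc bond (back to the C7 ketone via its C6=C7 enol acetate), C13–C14, then C8–C15 and C9–C14 (back to a 7-oxo-8-ene and acetylene), and last the vinyl group of sclareol.
2. Enabling feature: the tertiary carbinol C13 is bonded directly to C14, the carbon shared by the cyclobutane and the cyclopentane. With C14=C15 as a cyclobutene and C13 as the carbonyl of a 3-oxobutyl chain on C9, the C13–C14 bond is the retron of a reductive ketone–alkene coupling.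
3. Forward: rings A and B and the chain C11–C12–C13–C16 come from sclareol; the four-membered ring is fused on by enone–acetylene [2+2] photoaddition; SmI2 closes the five-membered ring; the C6 acetate is placed last.
4. Stereochemistry: C5 and C10 come from sclareol; C8 and C9 from photoaddition on the α face, anti to the C10 methyl; C14 from the tether (cis fusion); C13 from the anti ketyl transition state; C6 from α-face epoxidation of the enol acetate followed by a 1,2-acyl shift with inversion.

Key step: step 8

Assumption: hydride reduction of ketone 8 is taken to give the 7β-carbinol; the configuration at C7 is of no consequence because C7 is oxidised back to the ketone in step 9.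

**Route**

Step 1
Reactants: 1 (−)-sclareol
Product: 3 8α-hydroxy-14,15-dinorlabdan-13-one, via labdane-8α,13,14,15-tetrol 2 (not isolated)
Conditions: OsO4 (cat.), NaIO4, THF/H2O, 45 °C
Reagents that add atoms: none
Why: Lemieux–Johnson oxidation, in which catalytic dihydroxylation of the vinyl group gives a 13,14,15-triol unit that periodate cleaves twice, so that the C13 carbinol becomes the methyl ketone while the tertiary C8 carbinol is untouched and no stereocentre is formed.

Step 2
Reactants: 3 8α-hydroxy-14,15-dinorlabdan-13-one
Product: 4 14,15-dinorlabd-8-en-13-one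
Conditions: HI (57% aq., cat.), PhH, 80 °C
Reagents that add atoms: none
Why: Acid-catalysed E1 dehydration of the tertiary C8 alcohol under equilibrating conditions, so that the alkene isomers (and any cyclic enol ether formed with the C13 ketone) should drain to the thermodynamically preferred tetrasubstituted C8=C9 alkene, leaving C5 and C10 untouched.

Step 3
Reactants: 4 14,15-dinorlabd-8-en-13-one
Product: 5 14,15-dinorlabd-8-ene-7,13-dione
Conditions: CrO3, 3,5-dimethylpyrazole, CH2Cl2, −20 °C
Reagents that add atoms: chromium trioxide, O=[Cr](=O)=O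
Why: Allylic oxidation with the CrO3–3,5-dimethylpyrazole complex, which should attack the ring methylene C7 (axial C–H aligned with the π bond) in preference to C11 (crowded by quaternary C10), as is usual for 8-ene labdanes and drimanes, to give the conjugated 7-oxo-8-ene.

Step 4
Reactants: 5 14,15-dinorlabd-8-ene-7,13-dione
Product: 6 13,13-ethylenedioxy-14,15-dinorlabd-8-en-7-one
Conditions: (TMSOCH2)2, TMSOTf (cat.), CH2Cl2, −78 °C
Reagents that add atoms: 1,2-bis(trimethylsilyloxy)ethane, C[Si](C)(C)OCCO[Si](C)(C)C
Why: Noyori ketalisation, which at low temperature converts the saturated methyl ketone into its dioxolane while the hindered conjugated C7 ketone does not react, leaving C7 as the only carbonyl open to hydride in step 6.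

Step 5
Reactants: 6 13,13-ethylenedioxy-14,15-dinorlabd-8-en-7-one; 7 acetylene
Product: 8 cyclobutene ketone (7-oxo, C14=C15 bridge cis-fused on the α face of C8–C9, C13 dioxolane)
Conditions: C2H2 (sat.), CH2Cl2, hν (medium-pressure mercury lamp, uranium-glass filter, λ > 330 nm), −78 °C
Reagents that add atoms: none
Why: Enone–alkyne [2+2] photocycloaddition through the enone triplet, in which the β-carbon C9 bonds axially on the α face, anti to the C10 methyl, and the four-membered ring can only close cis on that face, setting C8 (methyl β) and C9 (chain β) together, while the long-wavelength filter keeps the β,γ-unsaturated ketone product from absorbing.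

Step 6
Reactants: 8 cyclobutene ketone
Product: 9 cyclobutene 7β-carbinol (C13 dioxolane)
Conditions: NaBH4, MeOH/THF, 0 °C
Reagents that add atoms: none
Why: Borohydride reduction of the only free carbonyl (dioxolane and cyclobutene are inert), with hydride expected from the α face away from the axial C8 methyl to give the 7β-carbinol, a temporary stereocentre whose formation also removes the acid-sensitive β,γ-unsaturated ketone before step 7.

Step 7
Reactants: 9 cyclobutene 7β-carbinol (C13 dioxolane)
Product: 10 cyclobutene 7β-carbinol with 9β-(3-oxobutyl) chain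
Conditions: 1 M aq. HCl, THF, rt
Reagents that add atoms: water, O
Why: Acid-catalysed acetal hydrolysis frees the C13 methyl ketone, while the neopentyl homoallylic C7 carbinol and the cyclobutene should not ionise in dilute acid at room temperature.

Step 8
Reactants: 10 cyclobutene 7β-carbinol with 9β-(3-oxobutyl) chain
Product: 11 tetracyclic 7β,13-diol
Conditions: SmI2 (2.5 equiv), HMPA, t-BuOH, THF, 0 °C
Reagents that add atoms: none
Why: SmI2–HMPA transfers one electron to the C13 carbonyl, the samarium ketyl adds to C14 of the strained cyclobutene, and the resulting C15 cyclobutyl radical is reduced by a second SmI2 to an organosamarium that t-BuOH protonates. The closest known reaction type is the SmI2/HMPA reductive ketyl–olefin cyclisation of δ,ε-unsaturated methyl ketones onto unactivated alkenes, here assisted by the strain of the cyclobutene. The cyclopentane C9–C11–C12–C13–C14 closes in the 5-exo-trig mode, the 6-endo alternative at C15 requiring a bridged ring across the four-membered ring. C14 is fixed by the tether: the chain on C9 can reach only the cyclobutene face on which it stands, so the bicyclo[3.2.0]heptane is cis-fused and H14 ends on the ring B side. C13 is set by the anti transition state, in which the HMPA-solvated O–Sm group turns away from the alkene carbon C15 and the methyl lies over the four-membered ring, so the hydroxyl ends anti to C15. The step needs reduction of a single ketone without opening of the four-membered ring, which the substrate secures by holding C7 at the carbinol level (no ketyl and hence no cyclobutylcarbinyl radical next to C8) and because a cyclobutyl radical at C15 does not fragment.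

Step 9
Reactants: 11 tetracyclic 7β,13-diol
Product: 12 tetracyclic 13-hydroxy-7-ketone
Conditions: n-Pr4N[RuO4] (cat.), NMO, 4 Å MS, CH2Cl2, rt
Reagents that add atoms: none
Why: Ley–Griffith oxidation converts the secondary C7 carbinol into the ketone (erasing the temporary C7 stereocentre), while the tertiary C13 alcohol cannot be oxidised and the non-acidic medium spares this cyclobutylcarbinyl tertiary alcohol.

Step 10
Reactants: 12 tetracyclic 13-hydroxy-7-ketone
Product: 13 13-O-trimethylsilyl 7-ketone
Conditions: TMS-imidazole, CH2Cl2, rt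
Reagents that add atoms: 1-(trimethylsilyl)imidazole, C[Si](C)(C)n1ccnc1
Why: Silylation of the tertiary alcohol with a neutral silyl donor that does not enolise the hindered ketone, so that the C13 oxygen cannot be acetylated in step 11.

Step 11
Reactants: 13 13-O-trimethylsilyl 7-ketone
Product: 14 C6=C7 enol acetate (13-O-TMS)
Conditions: KN(SiMe3)2, THF, −78 °C; then Ac2O, −78 → 0 °C
Reagents that add atoms: acetic anhydride, CC(=O)OC(C)=O
Why: Because C8 is quaternary, deprotonation can occur only at C6 and gives a single potassium enolate, whose O-acylation by acetic anhydride (enolate trapping, favoured for a hindered potassium enolate) should give the C6=C7 enol acetate.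

Step 12
Reactants: 14 C6=C7 enol acetate (13-O-TMS)
Product: 15 6α,7α-epoxy-7β-acetate (13-O-TMS)
Conditions: DMDO, acetone, 0 °C
Reagents that add atoms: dimethyldioxirane, CC1(C)OO1
Why: Neutral dioxirane epoxidation of the electron-rich enol ester, with oxygen delivered to the α face because the β face of C6=C7 is screened by the axial methyls on C4, C8 and C10, which sets C6 and C7 of the acetoxy epoxide.

Step 13
Reactants: 15 6α,7α-epoxy-7β-acetate (13-O-TMS)
Product: 17 CNP0330581.1 (6β-acetoxy-13-hydroxy-7-ketone), via 6β-acetoxy-7-ketone TMS ether 16 (not isolated)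
Conditions: PhMe, 150 °C (sealed tube, base-washed glass); then PPTS, MeOH, 0 °C → rt
Reagents that add atoms: none
Why: Thermal enol ester epoxide rearrangement, in which the acetoxy group on C7 shifts through a five-membered cyclic transition state to C6 on the β face as the C6–O epoxide bond breaks (inversion at C6, the outcome known for steroidal enol acetate epoxides), giving the axial 6β-acetate and the C7 ketone, after which mild methanolysis removes the tertiary TMS ether without epimerising C6.

**Compound list**

1 | (−)-sclareol, (13R)-labd-14-ene-8α,13-diol | C1C[C@@](C)(O)[C@H](CC[C@@](C)(O)C=C)[C@@]2(C)CCCC(C)(C)[C@H]12 | starting material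
2 | (13R)-labdane-8α,13,14,15-tetrol (both C14 epimers) | C1C[C@@](C)(O)[C@H](CC[C@@](C)(O)C(O)CO)[C@@]2(C)CCCC(C)(C)[C@H]12 | intermediate (not isolated)
3 | 8α-hydroxy-14,15-dinorlabdan-13-one | C1C[C@@](C)(O)[C@H](CCC(C)=O)[C@@]2(C)CCCC(C)(C)[C@H]12 | intermediate
4 | 14,15-dinorlabd-8-en-13-one (tetrasubstituted C8=C9) | C1CC(C)=C(CCC(C)=O)[C@@]2(C)CCCC(C)(C)[C@H]12 | intermediate
5 | 14,15-dinorlabd-8-ene-7,13-dione | C1C(=O)C(C)=C(CCC(C)=O)[C@@]2(C)CCCC(C)(C)[C@H]12 | intermediate
6 | 13,13-ethylenedioxy-14,15-dinorlabd-8-en-7-one (dioxolane of the side-chain ketone) | C1C(=O)C(C)=C(CCC3(C)OCCO3)[C@@]2(C)CCCC(C)(C)[C@H]12 | intermediate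
7 | acetylene | C#C | starting material
8 | cyclobutene ketone: 7-ketone, C14=C15 bridge (C14 on C9, C15 on C8) cis-fused on the α face, 8β-methyl, 9β-(3,3-ethylenedioxybutyl), 5α-H, 10β-methyl | C1C(=O)[C@@]2(C)C=C[C@@]2(CCC3(C)OCCO3)[C@@]2(C)CCCC(C)(C)[C@H]12 | intermediate
9 | 7β-carbinol of 8 (C13 dioxolane retained) | C1[C@H](O)[C@@]2(C)C=C[C@@]2(CCC3(C)OCCO3)[C@@]2(C)CCCC(C)(C)[C@H]12 | intermediate
10 | key-step precursor: 7β-hydroxy cyclobutene with 9β-(3-oxobutyl) chain | C1[C@H](O)[C@@]2(C)C=C[C@@]2(CCC(C)=O)[C@@]2(C)CCCC(C)(C)[C@H]12 | intermediate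
11 | key-step product: tetracyclic 7β,13-diol; cyclopentane cis-fused to the cyclobutane at C9–C14, H14 on the ring B side, 13-OH anti to C15, 13-methyl syn to C15 | C1[C@H](O)[C@@]2(C)C[C@H]3[C@@]2(CC[C@]3(C)O)[C@@]2(C)CCCC(C)(C)[C@H]12 | intermediate
12 | tetracyclic 13-hydroxy-7-ketone | C1C(=O)[C@@]2(C)C[C@H]3[C@@]2(CC[C@]3(C)O)[C@@]2(C)CCCC(C)(C)[C@H]12 | intermediate
13 | 13-O-trimethylsilyl ether of 12 | C1C(=O)[C@@]2(C)C[C@H]3[C@@]2(CC[C@]3(C)O[Si](C)(C)C)[C@@]2(C)CCCC(C)(C)[C@H]12 | intermediate
14 | C6=C7 enol acetate (7-acetoxy-6-ene), 13-O-TMS | C1=C(OC(C)=O)[C@@]2(C)C[C@H]3[C@@]2(CC[C@]3(C)O[Si](C)(C)C)[C@@]2(C)CCCC(C)(C)[C@H]12 | intermediate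
15 | 6α,7α-epoxy-7β-acetate, 13-O-TMS | O1[C@H]2[C@]1(OC(C)=O)[C@@]3(C)C[C@H]4[C@@]3(CC[C@]4(C)O[Si](C)(C)C)[C@@]3(C)CCCC(C)(C)[C@H]23 | intermediate
16 | 6β-acetoxy-7-ketone, 13-O-TMS | CC(=O)O[C@@H]1C(=O)[C@@]2(C)C[C@H]3[C@@]2(CC[C@]3(C)O[Si](C)(C)C)[C@@]2(C)CCCC(C)(C)[C@H]12 | intermediate (not isolated)
17 | CNP0330581.1: 6β-acetoxy-13-hydroxy-7-ketone | CC(=O)O[C@@H]1C(=O)[C@@]2(C)C[C@H]3[C@@]2(CC[C@]3(C)O)[C@@]2(C)CCCC(C)(C)[C@H]12 | target

**Step count and risks**

Total steps: 13. Longest linear sequence: 13 steps from sclareol (acetylene enters in step 5).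

Steps most likely to fail:

Step 5. The short-lived triplet of a fully substituted enone may be trapped inefficiently by a dissolved gas, and the β,γ-unsaturated ketone product may undergo secondary photochemistry (1,3-acyl shift) as conversion rises. The fallback sets out from 6 and returns at 9. Irradiation of 6 in excess (Z)-1,2-dichloroethene should give the saturated dichlorocyclobutane ketone F1 (cis-fused on the α face, chlorine epimers), which has no alkene to start an acyl shift. NaBH4 then reduces C7 to the dichloro carbinol F2. Reductive 1,2-dechlorination with NaC10H8 (sodium naphthalenide) in THF at −78 °C unveils the cyclobutene and gives 9.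

Step 8. The ketyl may be reduced to the open-chain secondary carbinol before ring closure, or the anti preference at C13 may be eroded by the crowded surroundings of C8 and C10. The fallback sets out from 10 and returns at 11; it forms the same C13–C14 bond with a carbon radical and introduces the oxygen afterwards. Condensation with N2H4·H2O gives the hydrazone F3. Barton iodination (I2, tetramethylguanidine) gives the 2-iodo-1-alkene F4. Bu3SnH/AIBN in PhH at 80 °C generates the C13 vinyl radical, which closes 5-exo onto C14 (cis fusion again enforced by the tether) to give the 13-methylene tetracycle F5. DMDO should epoxidise the methylene on the face turned away from C15 to give the spiro-epoxide F6. LiAlH4 opens F6 at its CH2 terminus, leaving the C13 hydroxyl anti to C15 and giving 11.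

Step 13. The acyl shift may follow the ionic pathway with retention, so that the acetate arrives on the α face, or the concerted shift may fail on a β face crowded by three axial methyls. The fallback sets out from 13 and returns at 17. KN(SiMe3)2 and PhNTf2 give the enol triflate F7. Reduction with Pd(OAc)2, PPh3, HCO2H and Et3N in DMF gives the 6-ene F8. DMDO epoxidises the α face to give the 6α,7α-epoxide F9. Warm acetic acid should open F9 trans-diaxially (Fürst–Plattner), acetate entering C6 from the β face, and cleave the TMS ether, to give the 6β-acetoxy-7α,13-diol F10. Oxidation of the C7 carbinol with n-Pr4N[RuO4] (cat.) and NMO then gives 17.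

**Further compounds**

F1 | step 5 | 14,15-dichlorocyclobutane 7-ketone with C13 dioxolane (α-face cis-fused, chlorine epimers) | C1C(=O)[C@@]2(C)C(Cl)C(Cl)[C@@]2(CCC3(C)OCCO3)[C@@]2(C)CCCC(C)(C)[C@H]12
F2 | step 5 | 14,15-dichlorocyclobutane 7β-carbinol with C13 dioxolane | C1[C@H](O)[C@@]2(C)C(Cl)C(Cl)[C@@]2(CCC3(C)OCCO3)[C@@]2(C)CCCC(C)(C)[C@H]12
F3 | step 8 | C13 hydrazone of 10 | C1[C@H](O)[C@@]2(C)C=C[C@@]2(CCC(C)=NN)[C@@]2(C)CCCC(C)(C)[C@H]12
F4 | step 8 | 9β-(3-iodobut-3-enyl) cyclobutene 7β-carbinol | C1[C@H](O)[C@@]2(C)C=C[C@@]2(CCC(I)=C)[C@@]2(C)CCCC(C)(C)[C@H]12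
F5 | step 8 | 13-methylene tetracyclic 7β-carbinol | C1[C@H](O)[C@@]2(C)C[C@H]3[C@@]2(CCC3=C)[C@@]2(C)CCCC(C)(C)[C@H]12
F6 | step 8 | C13 spiro-epoxide of F5 (oxygen anti to C15) | C1[C@H](O)[C@@]2(C)C[C@H]3[C@@]2(CC[C@@]34CO4)[C@@]2(C)CCCC(C)(C)[C@H]12
F7 | step 13 | C6=C7 enol triflate, 13-O-TMS | C1=C(OS(=O)(=O)C(F)(F)F)[C@@]2(C)C[C@H]3[C@@]2(CC[C@]3(C)O[Si](C)(C)C)[C@@]2(C)CCCC(C)(C)[C@H]12
F8 | step 13 | tetracyclic 6-ene, 13-O-TMS | C1=C[C@@]2(C)C[C@H]3[C@@]2(CC[C@]3(C)O[Si](C)(C)C)[C@@]2(C)CCCC(C)(C)[C@H]12
F9 | step 13 | 6α,7α-epoxide, 13-O-TMS | O1[C@H]2[C@@H]1[C@@]3(C)C[C@H]4[C@@]3(CC[C@]4(C)O[Si](C)(C)C)[C@@]3(C)CCCC(C)(C)[C@H]23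
F10 | step 13 | 6β-acetoxy-7α,13-diol | CC(=O)O[C@@H]1[C@@H](O)[C@@]2(C)C[C@H]3[C@@]2(CC[C@]3(C)O)[C@@]2(C)CCCC(C)(C)[C@H]12
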